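(Its constants are invented; the run is a simulation.)

Late in this run I expected the flask to stand still, so I set out to reckon its resting mixture and how soon it got there.

    substrate + catalyst ⇌ target + catalyst, rate k1*[substrate]*[catalyst] forward; the back reaction follows from the equilibrium constant (K1 = 19, k1 = 880 /M/s)
    catalyst ⇌ dormant form (K2 = 0.33, k2 = 0.0038 /s)
    target + catalyst ⇌ isomer of the product + catalyst, rate k3*[catalyst]*[target] forward; the back reaction follows from the equilibrium constant (K3 = 2.4, k3 = 410 /M/s)

substrate 0.010 M; catalyst 0.1 mol% (in portions, 2); time 5.0 h; the portions of catalyst follow each other after 40 s, the first at the start

* at 5.0 h, what has stopped the reaction, if anything has (forward and back rates have come level / no working catalyst is left / it is still moving)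
* conversion of substrate at 5.0 h
* amount of target at 5.0 h, in percent of the substrate charged
* amount of isomer of the product at 5.0 h, in percent of the substrate charged

- the reaction counts as stopped when no species that holds the substrate changes by six tenths of a point or more over the second half of the time
- run time (flask): 5.0 h

I froze the catalyst first. Its exchange with the dormant form does not involve the substrate, so I held the working catalyst at its balance value, the charge divided by one plus the constant of that exchange:

[catalyst] = 7.52 × 10⁻⁶ M

With [catalyst] constant, each catalysed step became first-order (pseudo-first-order), and I could set up a ladder of relaxation half-lives, each taken by its own step, both ways together:

catalyst and dormant form: 45.3 s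

substrate and target: 99.5 s

target and isomer of the product: 2.65 min

On the first rung I expected the catalyst to settle towards its balance with the dormant form. The second portion was due after 40 s, sooner than the relaxation half-life of substrate and target, so I counted the full loading from then on. On the second rung I expected [target]/[substrate] to climb towards 19. On the third, which overlaps the second, I expected [isomer of the product]/[target] to climb towards 2.4.

The top rung, 2.65 min, fits about 113 times into 5.0 h, so I expected thermodynamic control. Both directions of each catalysed step carry [catalyst], so it cancels from the ratios:

substrate : target : isomer of the product = 1 : 19 : 45.6

My carried quantity was the end share of isomer, the product of the two constants over one plus the first constant plus that product: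

end share of isomer = 69.5%

The same ratios gave me 29.0% of target and a conversion of 98.5%.

The forecast said: forward and back rates have come level, with conversion 98.5%, target 29% and isomer of the product 69.5%. Its ground was that “5 h is far more than enough to reach equilibrium”.

The simulation of this flask gave: forward and back rates have come level, with conversion 98.5%, target 29.0% and isomer of the product 69.5%.

So this flask was a mixture at rest, and the forecast stood with it. The relaxation half-life of target and isomer of the product at 5.00 h was 2.65 min, shorter than the 5.0 h of the run, and this flask held 69.5% of isomer at 2.50 h and 69.5% at 5.00 h, against my end share of 69.5%.

The neighbouring flask, left until 20 h, has the same constants, and time does not enter the end share, so I carried 69.5% over to it. Its simulation gave 69.5% of isomer of the product.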